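In the dawn run, monomer in chains gains less over the last day read than over the day before, so I replace the curve by its mean slope s, the share of the charge gained per day between neighbouring readings, and set it at the midpoint of each interval.

| flask | free monomer | initiator | remark | time |
|---|---|---|---|---|
| dawn | 0.40 M | 10 mM | the very flask that is asked about, followed so far |  |
| flask | 0.40 M | 10 mM |  | 15 d |

- dawn (time / d: monomer in chains / %): 1.25: 20.0; 1.67: 27.6; 2.00: 33.2; 3.00: 44.8; 4.00: 51.0; 5.00: 54.2; 6.00: 54.1

(standard deviation of a reading: 0.5 percentage points)

* when, up to 15 d, the flask holds most monomer in chains
* the amount of monomer in chains, in percent of the free monomer charged, at that time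

- reactions considered so far: free monomer + initiator -> living end + monomer in chains; free monomer + living end -> monomer in chains + living end; 2 initiator -> spent initiator; monomer in chains -> over-reaction product

| midpoint | s |
|---|---|
| 3.50 d | 0.0620 d⁻¹ |
| 4.50 d | 0.0320 d⁻¹ |
| 5.50 d | −0.00100 d⁻¹ |

Down the column, s drops by 0.0300 d⁻¹ and then by 0.0330 d⁻¹. A slope from two readings scatters by 0.00707 d⁻¹, and the two drops differ by less than that. So over these rows s falls along a straight line within the scatter, and on such a line the mean over an interval is the slope at its midpoint. The mean therefore costs no error beyond the scatter.

The last two rows put the zero of s at 5.47 d. I carry this crossing time t_p, when the net gain of monomer in chains passes zero, give or take 0.214 d. For the height I take the reading beside it, 54.2%.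

The forecast says 6 d and 55%, “followed by a slow decline or a flat plateau”. My t_p is earlier than its time.

The flask gives 5.42 d and 54.2%, inside the forecast's margins.

    free monomer + initiator → living end + monomer in chains (k = 0.0750 M⁻¹ h⁻¹)
    free monomer + living end → monomer in chains + living end, rate k2*[living end]*[free monomer] (k = 3.90 M⁻¹ h⁻¹)
    2 initiator → spent initiator (k = 6.20 M⁻¹ h⁻¹)
    monomer in chains → over-reaction product (k = 0.00540 h⁻¹)

In this flask, monomer in chains, an intermediate in series reactions, is made 2.92 times faster than it is used up at 2.77 d, each step taken net, while at 15.0 d the same ratio is 0.0872. The ratio passes one between those times, and that passing is what t_p reads from the slopes.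

The forecast's answer needs a stop later than t_p. The flask left until 4.0 d stops before 5.47 d, so t_p says it is still rising and its highest amount is its last, near the reading 51.0%. Computed, that highest amount is 51.3%, below the forecast's height.

The earlier runs and the new flask are simulated on assumed constants, and the scatter is random.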